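## Retrosynthetic overview

1. The C15–O angelate bond is made last, by oxidative copper coupling of angelic acid with a C15–B bond. That boron is tied to O6 in a six-membered cyclic hemiboronic ester, which keeps C15 cis to C6 and masks O6 while O8 is acetylated.
2. The cyclic hemiboronic ester comes from the 6,8-anti-diol by alkoxide-directed lithiation and borylation of the C15 methyl.
3. The anti-diol comes from the 6-hydroxy-8-ketone by 1,3-anti directed reduction (sets C8). The hydroxy ketone comes from an achiral ring dienone by enantioselective copper-catalysed conjugate borylation and oxidation (forms C6–O, sets C6 and C7).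
4. The dienone comes from germacrone by 1,4-hydrosilylation and Saegusa–Ito oxidation, which moves the enone double bond into the ring.
5. Rings: the ten-membered carbocycle is carried over from germacrone. The only ring formed is the temporary oxaborinine (step 4), opened again in step 6.

Assumption: germacrone (bulk isolate from zdravetz or Curcuma oil) counts as a cheap commercial starting material; germacrane numbering is used throughout (C14 on C10, C15 on C4, isopropyl on C7).

## Route

Step 1
Reactants: 1 germacrone
Product: 3 (1(10)E,4E,6Z)-germacra-1(10),4,6-trien-8-one, via triethylsilyl enol ether 2 (not isolated)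
Conditions: Et3SiH (1.05 equiv), RhCl(PPh3)3 (1 mol%), PhMe, 50 °C; strip volatiles; Pd(OAc)2 (1.05 equiv), MeCN, 25 °C
Reagents that add atoms: triethylsilane, CC[SiH](CC)CC
Why: Rhodium-catalysed 1,4-hydrosilylation of the s-cis isopropylidene enone (as for pulegone) fixes the enol ether at C7=C8, and Saegusa–Ito oxidation (β-hydride elimination from the palladium enolate) can only take a C6 hydrogen productively, because C10 carries no hydrogen and loss of H11 merely returns 1, so the double bond moves into the ring and into conjugation with C4=C5; no stereocentre is formed.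

Step 2
Reactants: 3 (1(10)E,4E,6Z)-germacra-1(10),4,6-trien-8-one
Product: 5 (1(10)E,4E,6S,7S)-6-hydroxygermacra-1(10),4-dien-8-one, via pinacol boronate 4 (not isolated)
Conditions: CuCl (5 mol%), (R)-DTBM-SEGPHOS (6 mol%), NaOtBu (10 mol%), B2pin2 (1.2 equiv), MeOH (2 equiv), THF, 0 to 25 °C; then NaBO3·4H2O, THF/H2O, 25 °C
Reagents that add atoms: bis(pinacolato)diboron, CC1(C)OB(OC1(C)C)B1OC(C)(C)C(C)(C)O1; sodium perborate, [Na+].[Na+].O[B-]1(O)OO[B-](O)(O)OO1
Why: Copper-catalysed enantioselective conjugate borylation followed by stereoretentive perborate oxidation of the C–B bond: the boryl–copper–bisphosphine adds 1,4 to the only electron-poor alkene (1,6-attack would have to hit the fully substituted C4), the ligand selects the enone face so that C6 becomes S (the ligand antipode is used if the sense turns out opposite), and C7 is set on protonation and base equilibration of the enolisable α-centre to the isomer with isopropyl anti to the C6 substituent (7S in 5).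

Step 3
Reactants: 5 (1(10)E,4E,6S,7S)-6-hydroxygermacra-1(10),4-dien-8-one
Product: 6 (1(10)E,4E,6S,7R,8S)-germacra-1(10),4-diene-6,8-diol
Conditions: Me4NBH(OAc)3 (5 equiv), MeCN/AcOH 1:1, −35 °C
Reagents that add atoms: none
Why: Evans–Saksena reduction: exchange of an acetate for the C6 hydroxyl gives an alkoxydiacetoxyborohydride that delivers hydride intramolecularly to C8 through a chair transition state, which gives the 1,3-anti diol (8S) without touching C6 or C7 (the 7R label is only a priority change).

Step 4
Reactants: 6 (1(10)E,4E,6S,7R,8S)-germacra-1(10),4-diene-6,8-diol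
Product: 8 cyclic hemiboronic ester of (1(10)E,4E,6S,7R,8S)-15-boronogermacra-1(10),4-diene-6,8-diol (B–OH bridging C15 and O6; 8-OH free), via trilithio species 7 (not isolated)
Conditions: n-BuLi (3.5 equiv), TMEDA (3.5 equiv), Et2O/hexane, 0 to 25 °C; B(OMe)3 (4 equiv), −78 to 0 °C; aq. NH4Cl
Reagents that add atoms: n-butyllithium, [Li]CCCC; trimethyl borate, COB(OC)OC; water, O
Why: Alkoxide-directed allylic lithiation (the reaction that gives the Z-dianion of prenol) followed by borate trapping: the C6 lithium alkoxide guides the base to the C15 methyl held cis to it across C4=C5 (six-membered chelate), whereas the 8α-alkoxide is expected to sit on the ring face opposite to C14, and the allyl anion is borylated at its primary terminus so that hydrolysis closes the six-membered hemiboronic ester and locks C15 cis to C6.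

Step 5
Reactants: 8 cyclic hemiboronic ester (8-OH free)
Product: 9 8-O-acetyl cyclic hemiboronic ester ((1(10)E,4E,6S,7S,8S); B–OH still bridging C15 and O6)
Conditions: Ac2O (1.5 equiv), pyridine, DMAP (5 mol%), CH2Cl2, 0 to 25 °C; pH 7 buffer
Reagents that add atoms: acetic anhydride, CC(=O)OC(C)=O
Why: DMAP-catalysed acetylation of the only free hydroxyl (O6 is bound to boron, and a second B–O8 bond would force a planar boron onto a bridgehead), with no change at any stereocentre.

Step 6
Reactants: 9 8-O-acetyl cyclic hemiboronic ester; 10 angelic acid ((2Z)-2-methylbut-2-enoic acid)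
Product: 11 [(1(10)E,4Z,6S,7S,8S)-8-acetoxy-6-hydroxygermacra-1(10),4-dien-15-yl] (2Z)-2-methylbut-2-enoate (target CNP0246594.1)
Conditions: Cu(OTf)2 (20 mol%), 4,4′-di-tert-butyl-2,2′-bipyridine (24 mol%), 10 (2 equiv), 2,6-lutidine (2.5 equiv), 4 Å MS, O2 (1 atm), MeCN, 30 °C; pH 7 buffer
Reagents that add atoms: none
Why: Proposed new method: copper-catalysed aerobic oxidative coupling of an allylic C(sp3)–B bond with a carboxylic acid (a Chan–Lam-type acyloxylation of an alkylboron); angelate coordinates the Lewis-acidic hemiboronic ester and assists transfer of the primary allyl group to divalent copper, oxidation gives a trivalent copper allyl carboxylate, and C–O reductive elimination at the unhindered C15 terminus (C5 is secondary and flanked by the boron-bound O6 and the fully substituted C4) forms the ester with the C4=C5 geometry unchanged, O6 staying on boron until work-up so that it cannot close a dihydrofuran and the angelate entering as an O-nucleophile so that it cannot isomerise to the tiglate; the closest known reaction types are the Chan–Lam esterification of arylboronic acids with carboxylic acids and the Chan–Lam amination of alkylboronic esters.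

## Compound list

1 | germacrone, (1(10)E,4E)-germacra-1(10),4,7(11)-trien-8-one | C/C1=C\CC(=C(C)C)C(=O)C/C(C)=C/CC1 | starting material
2 | 8-(triethylsilyloxy)-(1(10)E,4E,7Z)-germacra-1(10),4,7-triene (silyl enol ether, not isolated) | C/C1=C\CC(/C(C)C)=C(/O[Si](CC)(CC)CC)C/C(C)=C/CC1 | intermediate
3 | (1(10)E,4E,6Z)-germacra-1(10),4,6-trien-8-one, i.e. (2Z,4E,8E)-5,9-dimethyl-2-(propan-2-yl)cyclodeca-2,4,8-trien-1-one (achiral) | C/C1=C\C=C(\C(C)C)C(=O)C/C(C)=C/CC1 | intermediate
4 | (1(10)E,4E,6S,7R)-6-(4,4,5,5-tetramethyl-1,3,2-dioxaborolan-2-yl)germacra-1(10),4-dien-8-one (not isolated) | C/C1=C\[C@H](B2OC(C)(C)C(C)(C)O2)[C@H](C(C)C)C(=O)C/C(C)=C/CC1 | intermediate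
5 | (1(10)E,4E,6S,7S)-6-hydroxygermacra-1(10),4-dien-8-one | C/C1=C\[C@H](O)[C@H](C(C)C)C(=O)C/C(C)=C/CC1 | intermediate
6 | (1(10)E,4E,6S,7R,8S)-germacra-1(10),4-diene-6,8-diol | C/C1=C\[C@H](O)[C@H](C(C)C)[C@@H](O)C/C(C)=C/CC1 | intermediate
7 | 15-lithio-6,8-bis(lithiooxy) derivative of 6 (not isolated) | [Li]C/C1=C\[C@H](O[Li])[C@H](C(C)C)[C@@H](O[Li])C/C(C)=C/CC1 | intermediate
8 | cyclic hemiboronic ester, (1(10)E,4E,6S,7R,8S): B(OH) bridges C15 and O6 (ring O6–B–C15–C4=C5–C6), 8-OH free | OB1C/C2=C\[C@H](O1)[C@H](C(C)C)[C@@H](O)C/C(C)=C/CC2 | intermediate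
9 | 8-O-acetyl cyclic hemiboronic ester, (1(10)E,4E,6S,7S,8S) | OB1C/C2=C\[C@H](O1)[C@H](C(C)C)[C@@H](OC(C)=O)C/C(C)=C/CC2 | intermediate
10 | angelic acid, (2Z)-2-methylbut-2-enoic acid | C/C=C(/C)C(O)=O | starting material
11 | [(1(10)E,4Z,6S,7S,8S)-8-acetoxy-6-hydroxygermacra-1(10),4-dien-15-yl] (2Z)-2-methylbut-2-enoate | C/C=C(/C)C(=O)OC/C1=C\[C@H](O)[C@H](C(C)C)[C@@H](OC(C)=O)C/C(C)=C/CC1 | target

## Step count and risks

Total steps: 6. Longest linear sequence: 6 (1 to 11; angelic acid 10 is used as purchased).

The three steps most likely to fail are steps 6, 4 and 2.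

The first is step 6, the proposed new coupling. The allyl–boron bond may transmetalate slowly or protodeboronate, the carboxylate may be delivered to C5 with allylic transposition, or O6 may leave boron early and close the 6,15-ether. The fallback sets out from 9 and returns at 11. NaBO3·4H2O in THF/H2O oxidises the C15–B bond with retention and leaves the acetate alone, giving (1(10)E,4Z,6S,7S,8S)-8-acetoxygermacra-1(10),4-diene-6,15-diol F1. Angelic acid 10 is converted with 2,4,6-trichlorobenzoyl chloride and Et3N in toluene into angelic 2,4,6-trichlorobenzoic anhydride F2. F2 then acylates the primary allylic hydroxyl of F1 selectively (toluene, 60 °C, no DMAP, so the angelate does not isomerise) to give 11.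

The second is step 4. Lithiation may be unselective (for example C14 metalation guided by O8, or other allylic positions), or the trilithio species may be too insoluble. The fallback sets out from 6 and returns at 11 by vinylogous enone chemistry:
- MnO2 in CH2Cl2 oxidises only the allylic C6 alcohol to (1(10)E,4E,7R,8S)-8-hydroxygermacra-1(10),4-dien-6-one F3.
- TMSOTf/Et3N gives (1(10)E,5Z,7R,8S)-6,8-bis(trimethylsilyloxy)germacra-1(10),4(15),5-triene F4.
- Buffered mCPBA attacks the electron-rich terminal double bond of the dienol ether in preference to C1=C10 (vinylogous Rubottom oxidation), and work-up removes both silyl groups to give (1(10)E,4Z,7R,8S)-8,15-dihydroxygermacra-1(10),4-dien-6-one F5.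
- Mitsunobu esterification of the primary alcohol with 10 (PPh3, DIAD, THF, 0 °C) gives [(1(10)E,4Z,7R,8S)-8-hydroxy-6-oxogermacra-1(10),4-dien-15-yl] (2Z)-2-methylbut-2-enoate F6.
- Evans–Tishchenko reduction (catalyst preformed from SmI2, 30 mol%, and excess CH3CHO, THF, −10 °C) reduces C6 1,3-anti to the C8 hydroxyl and places the acetyl group on O8, giving 11 directly.

The third is step 2. On this macrocyclic, α-branched dienone the chiral copper catalyst may give low enantioselectivity or a poor C7 ratio. The fallback sets out from 3 and returns at 5. The borylation is run with achiral CuCl/Xantphos (B2pin2, NaOtBu, MeOH, THF; then NaBO3·4H2O). This gives 5 together with its mirror image: (1(10)E,4E,6R,7S)-6-(4,4,5,5-tetramethyl-1,3,2-dioxaborolan-2-yl)germacra-1(10),4-dien-8-one F7 is oxidised to (1(10)E,4E,6R,7R)-6-hydroxygermacra-1(10),4-dien-8-one F8. Amano lipase PS with vinyl acetate in MTBE should, by the Kazlauskas rule, acetylate the 6R alcohol to (1(10)E,4E,6R,7R)-6-acetoxygermacra-1(10),4-dien-8-one F9 and leave 5, which is separated by chromatography (at most half of the material).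

## Further compounds

F1 | step 6 | (1(10)E,4Z,6S,7S,8S)-8-acetoxygermacra-1(10),4-diene-6,15-diol | OC/C1=C\[C@H](O)[C@H](C(C)C)[C@@H](OC(C)=O)C/C(C)=C/CC1
F2 | step 6 | (2Z)-2-methylbut-2-enoic 2,4,6-trichlorobenzoic anhydride | C/C=C(/C)C(=O)OC(=O)c1c(Cl)cc(Cl)cc1Cl
F3 | step 4 | (1(10)E,4E,7R,8S)-8-hydroxygermacra-1(10),4-dien-6-one | C/C1=C\C(=O)[C@H](C(C)C)[C@@H](O)C/C(C)=C/CC1
F4 | step 4 | (1(10)E,5Z,7R,8S)-6,8-bis(trimethylsilyloxy)germacra-1(10),4(15),5-triene | C=C1/C=C(O[Si](C)(C)C)/[C@H](C(C)C)[C@@H](O[Si](C)(C)C)C/C(C)=C/CC1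
F5 | step 4 | (1(10)E,4Z,7R,8S)-8,15-dihydroxygermacra-1(10),4-dien-6-one | OC/C1=C\C(=O)[C@H](C(C)C)[C@@H](O)C/C(C)=C/CC1
F6 | step 4 | [(1(10)E,4Z,7R,8S)-8-hydroxy-6-oxogermacra-1(10),4-dien-15-yl] (2Z)-2-methylbut-2-enoate | C/C=C(/C)C(=O)OC/C1=C\C(=O)[C@H](C(C)C)[C@@H](O)C/C(C)=C/CC1
F7 | step 2 | (1(10)E,4E,6R,7S)-6-(4,4,5,5-tetramethyl-1,3,2-dioxaborolan-2-yl)germacra-1(10),4-dien-8-one | C/C1=C\[C@@H](B2OC(C)(C)C(C)(C)O2)[C@@H](C(C)C)C(=O)C/C(C)=C/CC1
F8 | step 2 | (1(10)E,4E,6R,7R)-6-hydroxygermacra-1(10),4-dien-8-one | C/C1=C\[C@@H](O)[C@@H](C(C)C)C(=O)C/C(C)=C/CC1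
F9 | step 2 | (1(10)E,4E,6R,7R)-6-acetoxygermacra-1(10),4-dien-8-one | C/C1=C\[C@@H](OC(C)=O)[C@@H](C(C)C)C(=O)C/C(C)=C/CC1
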